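**Plan**

- Retrosynthetic cuts, in order: the three galloyl ester C–O bonds; in the upper unit O1–C2 and the C2–aryl (ring B) bond; then C3–C4 and the lactol O1–C2 bond of upper ring C (the annulation); the carbinol C–C bond between upper ring A and C8 of the middle unit; last the middle C4–lower C8 interflavan bond.
- Forward: benzylated, silylated epicatechin is coupled with its C8-brominated, C4-activated twin to the middle–lower dimer. Its C8 aryllithium adds to an O-allyl salicylaldehyde (future upper ring A), and deallylation frees the ortho-hydroxy benzhydrol.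
- The derived ortho-quinone methide takes up the prolinol enamine of silyloxyacetaldehyde and closes upper ring C as a 3-silyloxychroman-2-ol. Aryl Grignard opening and Mitsunobu re-closure install ring B; desilylation, triple galloylation and hydrogenolysis finish.
- Enabling feature: O1, C8a, C4a and C4 of the upper unit, with C4 benzylic twice over because it also carries C8 of the middle unit, are the four atoms of a masked ortho-quinone methide. A C2–C3 two-carbon unit already bearing the C3 oxygen completes ring C.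
- Stereochemistry: C2/C3 of the lower and middle units come from (−)-epicatechin; middle C4 (4β) from anti attack on the C4 cation; upper C3 from the amine catalyst with C4 trans to it; upper C2 from Felkin-type addition followed by SN2 inversion.

Key step: step 10

Assumption: 3,4,5-tris(benzyloxy)benzoic acid (the tri-O-benzyl ether of gallic acid, used as the acylating reagent of step 14) and 4-bromo-1,2-bis(benzyloxy)benzene are bought as catalogue compounds; the diaryl carbinol carbon and the lactol carbon are carried as epimeric mixtures, because the first becomes planar and the second is opened later.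

Terms: Bn = benzyl; TBS = tert-butyldimethylsilyl. "Lower", "middle" and "upper" are the three flavan units of the trimer (lower = the unit with the C4 methylene). "Dimer" = [5,7,3',4'-tetra-O-benzyl-3-O-TBS-epicatechin]-(4β→8)-[5,7,3',4'-tetra-O-benzyl-3-O-TBS-epicatechin], i.e. middle plus lower unit; "dimer-8-yl" is this unit attached through C8 of the middle unit.

**Route**

Step 1
Reactants: 1 (−)-epicatechin
Product: 2 5,7,3',4'-tetra-O-benzyl-(−)-epicatechin
Conditions: BnBr (4.2 equiv), K2CO3, DMF, 0 °C → rt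
Reagents that add atoms: benzyl bromide, BrCc1ccccc1
Why: Williamson etherification takes the four phenols, which are far more acidic than the secondary C3 alcohol, so the 3-OH stays free and the mild carbonate base at low temperature should leave C2 and C3 untouched.

Step 2
Reactants: 2 5,7,3',4'-tetra-O-benzyl-(−)-epicatechin
Product: 3 5,7,3',4'-tetra-O-benzyl-3-O-TBS-(−)-epicatechin
Conditions: TBSCl, imidazole, DMF, rt
Reagents that add atoms: tert-butyldimethylsilyl chloride, CC(C)(C)[Si](C)(C)Cl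
Why: Standard silylation of a secondary alcohol (silyl chloride/imidazole) gives an ether that tolerates the later organolithium, Grignard and weak-acid steps without touching a stereocentre.

Step 3
Reactants: 3 5,7,3',4'-tetra-O-benzyl-3-O-TBS-(−)-epicatechin
Product: 4 5,7,3',4'-tetra-O-benzyl-3-O-TBS-4β-(2-ethoxyethoxy)epicatechin
Conditions: DDQ, EtOCH2CH2OH, CH2Cl2, rt
Reagents that add atoms: 2-ethoxyethanol, CCOCCO
Why: DDQ benzylic oxidation (hydride abstraction at C4, the cation being stabilised by the 5,7-dioxygenated ring A) with capture by the alcohol anti to the C2 aryl and C3 silyloxy groups should give the 4β ether, and either C4 epimer would serve because C4 is re-ionised in step 5.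

Step 4
Reactants: 4 5,7,3',4'-tetra-O-benzyl-3-O-TBS-4β-(2-ethoxyethoxy)epicatechin
Product: 5 8-bromo-5,7,3',4'-tetra-O-benzyl-3-O-TBS-4β-(2-ethoxyethoxy)epicatechin
Conditions: NBS (1.0 equiv), CH2Cl2, −78 → 0 °C
Reagents that add atoms: N-bromosuccinimide, O=C1CCC(=O)N1Br
Why: Electrophilic aromatic bromination of 5,7-di-O-benzyl flavans with NBS is known to go to C8, and the bromine both blocks self-condensation of the electrophile in step 5 and places the metalation handle unambiguously on the future middle unit.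

Step 5
Reactants: 5 8-bromo-5,7,3',4'-tetra-O-benzyl-3-O-TBS-4β-(2-ethoxyethoxy)epicatechin (electrophile); 3 5,7,3',4'-tetra-O-benzyl-3-O-TBS-(−)-epicatechin (nucleophile, 2 equiv, excess recovered)
Product: 6 C8-bromo dimer
Conditions: Me3SiOTf (cat.), CH2Cl2, −78 → −40 °C
Reagents that add atoms: none
Why: Lewis-acid-promoted Friedel–Crafts-type flavan coupling: Me3SiOTf ionises the C4 acetal to a ring-A-stabilised benzylic cation, which C8 of 3 attacks from the β face, anti to both the C2 aryl and C3 silyloxy groups, setting the 4β (3,4-trans) interflavan bond while the C8 bromine prevents oligomerisation.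

Step 6
Reactants: 7 2,4,6-trihydroxybenzaldehyde
Product: 8 2,4-bis(benzyloxy)-6-hydroxybenzaldehyde
Conditions: BnBr (2.0 equiv), K2CO3, DMF, 0 °C → rt
Reagents that add atoms: benzyl bromide, BrCc1ccccc1
Why: Williamson etherification takes the para OH and one ortho OH, after which the remaining ortho phenol is strongly hydrogen-bonded to the aldehyde and resists alkylation under these mild conditions.

Step 7
Reactants: 8 2,4-bis(benzyloxy)-6-hydroxybenzaldehyde
Product: 9 2-(allyloxy)-4,6-bis(benzyloxy)benzaldehyde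
Conditions: allyl bromide, K2CO3, DMF, 60 °C
Reagents that add atoms: allyl bromide, C=CCBr
Why: Williamson etherification of the chelated phenol under warmer conditions installs an allyl ether, which survives the aryllithium addition and can later be removed without acid in the presence of benzyl and silyl ethers.

Step 8
Reactants: 6 C8-bromo dimer; 9 2-(allyloxy)-4,6-bis(benzyloxy)benzaldehyde
Product: 11 [2-(allyloxy)-4,6-bis(benzyloxy)phenyl](dimer-8-yl)methanol, via C8-lithiated dimer 10 (not isolated)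
Conditions: t-BuLi (2 equiv), THF, −78 °C; then 9, −78 → −40 °C; H2O quench; chromatography on Et3N-deactivated silica
Reagents that add atoms: none
Why: Bromine–lithium exchange with t-BuLi, a reaction established for 8-bromo benzyl-protected flavan silyl ethers, followed by 1,2-addition of the aryllithium to the aldehyde forms the diaryl carbinol, whose new stereocentre is formed unselectively and is of no consequence because it becomes planar in step 10.

Step 9
Reactants: 11 [2-(allyloxy)-4,6-bis(benzyloxy)phenyl](dimer-8-yl)methanol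
Product: 12 [4,6-bis(benzyloxy)-2-hydroxyphenyl](dimer-8-yl)methanol
Conditions: Pd(PPh3)4 (5 mol %), morpholine, THF, rt
Reagents that add atoms: none
Why: Palladium-catalysed deallylation of an aryl allyl ether (Tsuji–Trost-type π-allyl formation with transfer of the allyl group to morpholine) frees the phenol under basic, non-ionising conditions that the acid-labile benzhydrol and the benzyl and silyl ethers should survive.

Step 10
Reactants: 12 [4,6-bis(benzyloxy)-2-hydroxyphenyl](dimer-8-yl)methanol; 13 (tert-butyldimethylsilyloxy)acetaldehyde (3 equiv)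
Product: 15 protected trimer bearing a 3-silyloxychroman-2-ol upper unit, via ortho-quinone methide 14 (not isolated)
Conditions: (S)-2-[diphenyl(trimethylsilyloxy)methyl]pyrrolidine (20 mol %), PhCO2H (20 mol %), CHCl3, 0 °C → rt
Reagents that add atoms: none
Why: PhCO2H reversibly ionises the doubly electron-rich benzhydrol 12, with loss of water, to ortho-quinone methide 14 while the pyrrolidine condenses with 13 to an E-enamine, whose nucleophilic carbon (the aldehyde α-carbon) adds to the exocyclic methide carbon (C3–C4 bond); the phenoxide then attacks the iminium carbon and hydrolysis of the N,O-acetal releases lactol 15 and the amine. The closest known reaction type is the secondary-amine/Brønsted-acid catalysed formal [4+2] annulation of in situ generated ortho-quinone methides with enolisable aldehydes, which gives 3,4-trans chroman-2-ols. Ring C of the upper unit closes by 6-exo-trig attack of O1 on the iminium carbon C2. C3 is controlled by the catalyst, whose diphenyl(silyloxy)methyl group shields one face of the s-trans enamine so that the (S)-amine should deliver 3R, and C4 is controlled relative to C3 by the anti (open, synclinal) approach, with the 3,4-cis adduct able to revert to the stabilised methide or to epimerise at C3 through the enamine so that the trans isomer should accumulate. The step needs 3R,4R (3,4-trans) geometry, attack only at the methide carbon and survival of the acid-sensitive 4β→8 bond and silyl ethers: the catalyst enantiomer is chosen to set the absolute sense over the bias of the chiral dimer, the two trioxygenated rings let a weak carboxylic acid suffice for ionisation, and the configuration of the carbinol carbon is irrelevant because C4 passes through a planar state.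

Step 11
Reactants: 15 protected trimer bearing a 3-silyloxychroman-2-ol upper unit; 16 4-bromo-1,2-bis(benzyloxy)benzene
Product: 19 ring-opened anti silyloxy carbinol, via aryl Grignard reagent 17 (not isolated), via ring-opened hydroxy aldehyde 18 (not isolated)
Conditions: 16, Mg, THF, rt; then 15 added to 17 (3 equiv), THF, −78 → −40 °C; H2O quench
Reagents that add atoms: none
Why: Grignard addition to a lactol: the first equivalent deprotonates and opens 15 to the α-silyloxy aldehyde, and the bulky, non-chelating silyloxy group directs polar Felkin–Anh (non-chelation) attack to give the anti silyloxy carbinol (S at the new carbinol carbon, ring A phenol free), the isomer required for inversion in step 12.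

Step 12
Reactants: 19 ring-opened anti silyloxy carbinol
Product: 20 dodeca-O-benzyl-3,3',3''-tris-O-TBS-procyanidin C1
Conditions: PPh3, DIAD, toluene, −20 → 0 °C
Reagents that add atoms: none
Why: Intramolecular Mitsunobu etherification, in which the phenol (the only acidic OH) displaces the oxyphosphonium of the benzylic alcohol by SN2 with inversion, turns the S carbinol into the 2R centre and closes upper ring C (6-exo-tet), the non-polar solvent and low temperature being chosen to suppress ionisation of the electron-rich benzylic position.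

Step 13
Reactants: 20 dodeca-O-benzyl-3,3',3''-tris-O-TBS-procyanidin C1
Product: 21 dodeca-O-benzyl-procyanidin C1 (three free 3-OH groups)
Conditions: HF·pyridine, pyridine/THF, 0 °C → rt
Reagents that add atoms: none
Why: Fluoride-mediated cleavage of the three secondary silyl ethers with pyridine-buffered HF should leave the benzyl ethers and both interflavan bonds intact and touches no stereocentre.

Step 14
Reactants: 21 dodeca-O-benzyl-procyanidin C1
Product: 22 dodeca-O-benzyl-procyanidin C1 3,3',3''-tris[3,4,5-tris(benzyloxy)benzoate]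
Conditions: 3,4,5-(BnO)3C6H2CO2H (6 equiv), DCC (6 equiv), 4-(dimethylamino)pyridine (DMAP, 1.5 equiv), CH2Cl2, rt
Reagents that add atoms: 3,4,5-tris(benzyloxy)benzoic acid, OC(=O)c1cc(OCc2ccccc2)c(OCc2ccccc2)c(OCc2ccccc2)c1
Why: Steglich esterification (carbodiimide activation with DMAP acyl transfer) is an established way to galloylate hindered flavan 3-ols; three equivalents of the acid are taken up, one at each secondary 3-OH, and configuration at each C3 is retained because no C–O bond at the stereocentre is broken.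

Step 15
Reactants: 22 dodeca-O-benzyl-procyanidin C1 3,3',3''-tris[3,4,5-tris(benzyloxy)benzoate]
Product: 23 procyanidin C1 3,3',3''-tri-O-gallate
Conditions: H2 (1 atm), Pd(OH)2/C, THF/MeOH/H2O, rt
Reagents that add atoms: none
Why: Catalytic hydrogenolysis removes all twenty-one benzyl ethers under neutral conditions that should spare the aryl esters, the C2–O1 bonds and the interflavan bonds, as is usual for benzyl-protected procyanidin gallates.

**Compound list**

1 | (−)-epicatechin, (2R,3R)-2-(3,4-dihydroxyphenyl)chroman-3,5,7-triol | Oc1cc(O)c2c(c1)O[C@H](c1ccc(O)c(O)c1)[C@H](O)C2 | starting material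
2 | 5,7,3',4'-tetra-O-benzyl-(−)-epicatechin (2R,3R; free 3-OH) | O[C@@H]1Cc2c(OCc9ccccc9)cc(OCc9ccccc9)cc2O[C@@H]1c4ccc(OCc9ccccc9)c(OCc9ccccc9)c4 | intermediate
3 | 5,7,3',4'-tetra-O-benzyl-3-O-TBS-(−)-epicatechin (2R,3R) | CC(C)(C)[Si](C)(C)O[C@@H]1Cc2c(OCc9ccccc9)cc(OCc9ccccc9)cc2O[C@@H]1c4ccc(OCc9ccccc9)c(OCc9ccccc9)c4 | intermediate
4 | 5,7,3',4'-tetra-O-benzyl-3-O-TBS-4β-(2-ethoxyethoxy)epicatechin (2,3-cis, 3,4-trans) | CC(C)(C)[Si](C)(C)O[C@@H]1[C@@H](OCCOCC)c2c(OCc9ccccc9)cc(OCc9ccccc9)cc2O[C@@H]1c4ccc(OCc9ccccc9)c(OCc9ccccc9)c4 | intermediate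
5 | 8-bromo-5,7,3',4'-tetra-O-benzyl-3-O-TBS-4β-(2-ethoxyethoxy)epicatechin | CC(C)(C)[Si](C)(C)O[C@@H]1[C@@H](OCCOCC)c2c(OCc9ccccc9)cc(OCc9ccccc9)c(Br)c2O[C@@H]1c4ccc(OCc9ccccc9)c(OCc9ccccc9)c4 | intermediate
6 | C8-bromo dimer: 8-bromo-[5,7,3',4'-tetra-O-benzyl-3-O-TBS-epicatechin]-(4β→8)-[5,7,3',4'-tetra-O-benzyl-3-O-TBS-epicatechin] | CC(C)(C)[Si](C)(C)O[C@@H]1[C@@H](c2c(OCc9ccccc9)cc(OCc9ccccc9)c3c2O[C@H](c4ccc(OCc9ccccc9)c(OCc9ccccc9)c4)[C@H](O[Si](C)(C)C(C)(C)C)C3)c2c(OCc9ccccc9)cc(OCc9ccccc9)c(Br)c2O[C@@H]1c4ccc(OCc9ccccc9)c(OCc9ccccc9)c4 | intermediate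
7 | 2,4,6-trihydroxybenzaldehyde | O=Cc1c(O)cc(O)cc1O | starting material
8 | 2,4-bis(benzyloxy)-6-hydroxybenzaldehyde | O=Cc1c(O)cc(OCc2ccccc2)cc1OCc2ccccc2 | intermediate
9 | 2-(allyloxy)-4,6-bis(benzyloxy)benzaldehyde | O=Cc1c(OCC=C)cc(OCc2ccccc2)cc1OCc2ccccc2 | intermediate
10 | C8-lithiated dimer (aryllithium at C8 of the middle unit; not isolated) | CC(C)(C)[Si](C)(C)O[C@@H]1[C@@H](c2c(OCc9ccccc9)cc(OCc9ccccc9)c3c2O[C@H](c4ccc(OCc9ccccc9)c(OCc9ccccc9)c4)[C@H](O[Si](C)(C)C(C)(C)C)C3)c2c(OCc9ccccc9)cc(OCc9ccccc9)c([Li])c2O[C@@H]1c4ccc(OCc9ccccc9)c(OCc9ccccc9)c4 | intermediate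
11 | [2-(allyloxy)-4,6-bis(benzyloxy)phenyl](dimer-8-yl)methanol, both carbinol epimers | CC(C)(C)[Si](C)(C)O[C@@H]1[C@@H](c2c(OCc9ccccc9)cc(OCc9ccccc9)c3c2O[C@H](c4ccc(OCc9ccccc9)c(OCc9ccccc9)c4)[C@H](O[Si](C)(C)C(C)(C)C)C3)c2c(OCc9ccccc9)cc(OCc9ccccc9)c(C(O)c3c(OCC=C)cc(OCc9ccccc9)cc3OCc9ccccc9)c2O[C@@H]1c4ccc(OCc9ccccc9)c(OCc9ccccc9)c4 | intermediate
12 | [4,6-bis(benzyloxy)-2-hydroxyphenyl](dimer-8-yl)methanol, both carbinol epimers (precursor of the key step) | CC(C)(C)[Si](C)(C)O[C@@H]1[C@@H](c2c(OCc9ccccc9)cc(OCc9ccccc9)c3c2O[C@H](c4ccc(OCc9ccccc9)c(OCc9ccccc9)c4)[C@H](O[Si](C)(C)C(C)(C)C)C3)c2c(OCc9ccccc9)cc(OCc9ccccc9)c(C(O)c3c(O)cc(OCc9ccccc9)cc3OCc9ccccc9)c2O[C@@H]1c4ccc(OCc9ccccc9)c(OCc9ccccc9)c4 | intermediate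
13 | (tert-butyldimethylsilyloxy)acetaldehyde | O=CCO[Si](C)(C)C(C)(C)C | starting material
14 | ortho-quinone methide: 3,5-bis(benzyloxy)-6-[(dimer-8-yl)methylidene]cyclohexa-2,4-dien-1-one (not isolated) | CC(C)(C)[Si](C)(C)O[C@@H]1[C@@H](c2c(OCc9ccccc9)cc(OCc9ccccc9)c3c2O[C@H](c4ccc(OCc9ccccc9)c(OCc9ccccc9)c4)[C@H](O[Si](C)(C)C(C)(C)C)C3)c2c(OCc9ccccc9)cc(OCc9ccccc9)c(C=C3C(=O)C=C(OCc9ccccc9)C=C3OCc9ccccc9)c2O[C@@H]1c4ccc(OCc9ccccc9)c(OCc9ccccc9)c4 | intermediate
15 | protected trimer whose upper unit is (3R,4R)-5,7-bis(benzyloxy)-3-(TBS-oxy)chroman-2-ol bonded through C4 to C8 of the middle unit (3,4-trans; lactol carbon as anomeric mixture) | CC(C)(C)[Si](C)(C)O[C@@H]1[C@@H](c2c(OCc9ccccc9)cc(OCc9ccccc9)c3c2O[C@H](c4ccc(OCc9ccccc9)c(OCc9ccccc9)c4)[C@H](O[Si](C)(C)C(C)(C)C)C3)c2c(OCc9ccccc9)cc(OCc9ccccc9)c([C@H]3c5c(OCc9ccccc9)cc(OCc9ccccc9)cc5OC(O)[C@@H]3O[Si](C)(C)C(C)(C)C)c2O[C@@H]1c4ccc(OCc9ccccc9)c(OCc9ccccc9)c4 | intermediate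
16 | 4-bromo-1,2-bis(benzyloxy)benzene | Brc1ccc(OCc2ccccc2)c(OCc2ccccc2)c1 | starting material
17 | 3,4-bis(benzyloxy)phenylmagnesium bromide (not isolated) | Br[Mg]c1ccc(OCc2ccccc2)c(OCc2ccccc2)c1 | intermediate
18 | ring-opened hydroxy aldehyde: (2R,3R)-3-[4,6-bis(benzyloxy)-2-hydroxyphenyl]-3-(dimer-8-yl)-2-(TBS-oxy)propanal (present as its magnesium phenoxide; not isolated) | CC(C)(C)[Si](C)(C)O[C@@H]1[C@@H](c2c(OCc9ccccc9)cc(OCc9ccccc9)c3c2O[C@H](c4ccc(OCc9ccccc9)c(OCc9ccccc9)c4)[C@H](O[Si](C)(C)C(C)(C)C)C3)c2c(OCc9ccccc9)cc(OCc9ccccc9)c([C@@H](c5c(OCc9ccccc9)cc(OCc9ccccc9)cc5O)[C@@H](O[Si](C)(C)C(C)(C)C)C=O)c2O[C@@H]1c4ccc(OCc9ccccc9)c(OCc9ccccc9)c4 | intermediate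
19 | anti silyloxy carbinol: (1S,2R,3R)-1-[3,4-bis(benzyloxy)phenyl]-3-[4,6-bis(benzyloxy)-2-hydroxyphenyl]-3-(dimer-8-yl)-2-(TBS-oxy)propan-1-ol | CC(C)(C)[Si](C)(C)O[C@@H]1[C@@H](c2c(OCc9ccccc9)cc(OCc9ccccc9)c3c2O[C@H](c4ccc(OCc9ccccc9)c(OCc9ccccc9)c4)[C@H](O[Si](C)(C)C(C)(C)C)C3)c2c(OCc9ccccc9)cc(OCc9ccccc9)c([C@@H](c5c(OCc9ccccc9)cc(OCc9ccccc9)cc5O)[C@@H](O[Si](C)(C)C(C)(C)C)[C@@H](O)c6ccc(OCc9ccccc9)c(OCc9ccccc9)c6)c2O[C@@H]1c4ccc(OCc9ccccc9)c(OCc9ccccc9)c4 | intermediate
20 | dodeca-O-benzyl-3,3',3''-tris-O-TBS-procyanidin C1: three 5,7,3',4'-tetra-O-benzyl-3-O-TBS-epicatechin units joined (4β→8),(4β→8) | CC(C)(C)[Si](C)(C)O[C@@H]1[C@@H](c2c(OCc9ccccc9)cc(OCc9ccccc9)c3c2O[C@H](c4ccc(OCc9ccccc9)c(OCc9ccccc9)c4)[C@H](O[Si](C)(C)C(C)(C)C)C3)c2c(OCc9ccccc9)cc(OCc9ccccc9)c([C@H]3c5c(OCc9ccccc9)cc(OCc9ccccc9)cc5O[C@H](c6ccc(OCc9ccccc9)c(OCc9ccccc9)c6)[C@@H]3O[Si](C)(C)C(C)(C)C)c2O[C@@H]1c4ccc(OCc9ccccc9)c(OCc9ccccc9)c4 | intermediate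
21 | dodeca-O-benzyl-procyanidin C1 (all phenols benzylated, three free 3-OH) | O[C@@H]1[C@@H](c2c(OCc9ccccc9)cc(OCc9ccccc9)c3c2O[C@H](c4ccc(OCc9ccccc9)c(OCc9ccccc9)c4)[C@H](O)C3)c2c(OCc9ccccc9)cc(OCc9ccccc9)c([C@H]3c5c(OCc9ccccc9)cc(OCc9ccccc9)cc5O[C@H](c6ccc(OCc9ccccc9)c(OCc9ccccc9)c6)[C@@H]3O)c2O[C@@H]1c4ccc(OCc9ccccc9)c(OCc9ccccc9)c4 | intermediate
22 | dodeca-O-benzyl-procyanidin C1 3,3',3''-tris[3,4,5-tris(benzyloxy)benzoate] | O=C(c7cc(OCc9ccccc9)c(OCc9ccccc9)c(OCc9ccccc9)c7)O[C@@H]1[C@@H](c2c(OCc9ccccc9)cc(OCc9ccccc9)c3c2O[C@H](c4ccc(OCc9ccccc9)c(OCc9ccccc9)c4)[C@H](OC(=O)c7cc(OCc9ccccc9)c(OCc9ccccc9)c(OCc9ccccc9)c7)C3)c2c(OCc9ccccc9)cc(OCc9ccccc9)c([C@H]3c5c(OCc9ccccc9)cc(OCc9ccccc9)cc5O[C@H](c6ccc(OCc9ccccc9)c(OCc9ccccc9)c6)[C@@H]3OC(=O)c7cc(OCc9ccccc9)c(OCc9ccccc9)c(OCc9ccccc9)c7)c2O[C@@H]1c4ccc(OCc9ccccc9)c(OCc9ccccc9)c4 | intermediate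
23 | procyanidin C1 3,3',3''-tri-O-gallate: epicatechin 3-O-gallate-(4β→8)-epicatechin 3-O-gallate-(4β→8)-epicatechin 3-O-gallate | O=C(O[C@@H]1[C@@H](c2c(O)cc(O)c3c2O[C@H](c2ccc(O)c(O)c2)[C@H](OC(=O)c2cc(O)c(O)c(O)c2)C3)c2c(O)cc(O)c([C@H]3c4c(O)cc(O)cc4O[C@H](c4ccc(O)c(O)c4)[C@@H]3OC(=O)c3cc(O)c(O)c(O)c3)c2O[C@@H]1c1ccc(O)c(O)c1)c1cc(O)c(O)c(O)c1 | target

**Count and risks**

Total step count: 15. Longest linear sequence: 13 steps (steps 1–5 and 8–15, from (−)-epicatechin).

Three steps most likely to fail: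

Step 10. The enamine may add too slowly or reversibly to the very stabilised, crowded quinone methide, so that self-aldolisation of the aldehyde takes over, and facial control may be incomplete where the chiral dimer opposes the catalyst. The fallback sets out from 12 and changes the two-carbon partner to an ester enolate equivalent at the lactone oxidation level. Methyl (tert-butyldimethylsilyloxy)acetate is converted with LiN(i-Pr)2 and Me3SiCl into 2-(tert-butyldimethylsilyloxy)-1-methoxy-1-(trimethylsilyloxy)ethene F1. This is added to 12 in a Mukaiyama–Michael reaction catalysed by one enantiomer of 3,3'-bis(2,4,6-triisopropylphenyl)-1,1'-binaphthyl-2,2'-diyl hydrogen phosphate, which ionises the carbinol and controls the face of the methide as its ion-pair partner. The adduct should lactonise on the neighbouring phenol to the 3-silyloxy-4-arylchroman-2-one F2, whose C3 centre can be equilibrated to the 3,4-trans isomer with a catalytic amine base. Reduction with i-Bu2AlH in CH2Cl2 at −78 °C should then return the route at lactol 15.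

Step 12. The activated benzylic oxyphosphonium may ionise, since the 3,4-bis(benzyloxy)phenyl group stabilises the cation. Closure would then occur without clean inversion, or elimination would compete, and any shortfall in the facial selectivity of step 11 is carried through. The fallback sets out from 19 and sets C2 by hydride delivery, not by displacement. Oxidation of the benzylic carbinol with MnO2 in CH2Cl2 should give the aryl ketone, which closes on the phenol to the 2-aryl-chroman-2-ol F3, whatever the carbinol configuration was. Ionic reduction with Et3SiH and BF3·OEt2 in CH2Cl2 at −78 °C proceeds through the 2-aryl oxocarbenium ion. Hydride should add axially and anti to the pseudoaxial C3 silyloxy group, which places the aryl group cis to the C3 oxygen and returns the route at 20.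

Step 8. The crowded aryllithium may add too slowly to the di-ortho-substituted, electron-rich aldehyde, so that proton transfer to the aryllithium (giving debrominated dimer) or decomposition on warming competes. The fallback sets out from 6 and reverses the roles of the two partners. Aryllithium 10 is quenched with the small electrophile N,N-dimethylformamide to give the dimer C8-carbaldehyde F4. This is treated in toluene/CH2Cl2 with bromomagnesium 3,5-bis(benzyloxy)phenoxide F5, made from commercial 3,5-bis(benzyloxy)phenol and EtMgBr. The magnesium ion binds the aldehyde and delivers it to one of the two equivalent ortho carbons of the phenoxide (ortho-selective hydroxyalkylation of a magnesium phenoxide). This should give the free ortho-hydroxy benzhydrol directly, so the route is rejoined at 12 and steps 6, 7 and 9 are no longer needed.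

**Further compounds**

F1 | step 10 | 2-(tert-butyldimethylsilyloxy)-1-methoxy-1-(trimethylsilyloxy)ethene | COC(O[Si](C)(C)C)=CO[Si](C)(C)C(C)(C)C
F2 | step 10 | protected trimer whose upper unit is (3R,4R)-5,7-bis(benzyloxy)-3-(TBS-oxy)chroman-2-one (3,4-trans lactone) | CC(C)(C)[Si](C)(C)O[C@@H]1[C@@H](c2c(OCc9ccccc9)cc(OCc9ccccc9)c3c2O[C@H](c4ccc(OCc9ccccc9)c(OCc9ccccc9)c4)[C@H](O[Si](C)(C)C(C)(C)C)C3)c2c(OCc9ccccc9)cc(OCc9ccccc9)c([C@H]3c5c(OCc9ccccc9)cc(OCc9ccccc9)cc5OC(=O)[C@@H]3O[Si](C)(C)C(C)(C)C)c2O[C@@H]1c4ccc(OCc9ccccc9)c(OCc9ccccc9)c4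
F3 | step 12 | protected trimer whose upper unit is 2-[3,4-bis(benzyloxy)phenyl]-5,7-bis(benzyloxy)-3-(TBS-oxy)chroman-2-ol (hemiketal, C2 unassigned; 3R,4R) | CC(C)(C)[Si](C)(C)O[C@@H]1[C@@H](c2c(OCc9ccccc9)cc(OCc9ccccc9)c3c2O[C@H](c4ccc(OCc9ccccc9)c(OCc9ccccc9)c4)[C@H](O[Si](C)(C)C(C)(C)C)C3)c2c(OCc9ccccc9)cc(OCc9ccccc9)c([C@H]3c5c(OCc9ccccc9)cc(OCc9ccccc9)cc5OC(O)(c6ccc(OCc9ccccc9)c(OCc9ccccc9)c6)[C@@H]3O[Si](C)(C)C(C)(C)C)c2O[C@@H]1c4ccc(OCc9ccccc9)c(OCc9ccccc9)c4
F4 | step 8 | dimer C8-carbaldehyde (formyl group at C8 of the middle unit) | CC(C)(C)[Si](C)(C)O[C@@H]1[C@@H](c2c(OCc9ccccc9)cc(OCc9ccccc9)c3c2O[C@H](c4ccc(OCc9ccccc9)c(OCc9ccccc9)c4)[C@H](O[Si](C)(C)C(C)(C)C)C3)c2c(OCc9ccccc9)cc(OCc9ccccc9)c(C=O)c2O[C@@H]1c4ccc(OCc9ccccc9)c(OCc9ccccc9)c4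
F5 | step 8 | bromomagnesium 3,5-bis(benzyloxy)phenoxide | Br[Mg]Oc1cc(OCc2ccccc2)cc(OCc2ccccc2)c1
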